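**Strategy.** The 21-membered ring is opened at C7–C8, the exact midpoint of the tetradecamethylene bridge that joins C3 of the hydroquinone ring B to C5 of the resorcinol-derived ring A. Because both flanks of this unfunctionalised CH2–CH2 bond are identical heptylene arms, both ends can carry the same group, a terminal alkene. Ring-closing olefin metathesis of a bis(oct-7-enyl) diaryl ether unites the two like-polarised alkene carbons with loss of ethylene and closes the macrocycle in one operation; the C7=C8 alkene left behind is erased in the final hydrogenation, which also removes the three benzyl ethers. The precursor comes from two symmetric dibromoarenes by Chan–Lam etherification and a double B-alkyl Suzuki–Miyaura coupling.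

Key step: step 6

Assumption: the target has no stereocentre, and the E/Z geometry of alkene 14 is left undefined because the last step saturates it; ring B is numbered C1 (O-aryl), C2 (OH), C3 (bridge), C5 (OH), and ring A C1 (O-aryl), C3 (OH), C5 (bridge).

Step 1
Reactants: 1 2,6-dibromobenzene-1,4-diol
Product: 2 2,5-bis(benzyloxy)-1,3-dibromobenzene
Conditions: BnBr (2.4 equiv), K2CO3, DMF, argon, rt to 50 °C
Reagents that add atoms: benzyl bromide, BrCc1ccccc1
Why: Williamson ether synthesis; both phenoxides, including the acidic one flanked by two bromines, should be benzylated cleanly, and exclusion of air prevents oxidation of the hydroquinone to the quinone.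

Step 2
Reactants: 2 2,5-bis(benzyloxy)-1,3-dibromobenzene
Product: 5 2,5-bis(benzyloxy)-3-bromophenol, via aryllithium 3 (not isolated), via dimethyl arylboronate 4 (not isolated)
Conditions: n-BuLi (1.05 equiv), THF, –78 °C; B(OMe)3, –78 to 0 °C; AcOH then 30% H2O2, 0 °C to rt
Reagents that add atoms: hydrogen peroxide, OO
Why: Bromine–lithium exchange on one of two equivalent bromides (a second exchange on the aryllithium is disfavoured), borylation and oxidative 1,2-migration from boron to oxygen should convert one C–Br into C–OH; the lithium sits meta to the remaining bromide, so no aryne can form.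

Step 3
Reactants: 6 1-(benzyloxy)-3,5-dibromobenzene
Product: 9 [3-(benzyloxy)-5-bromophenyl]boronic acid, via aryllithium 7 (not isolated), via diisopropyl arylboronate 8 (not isolated)
Conditions: n-BuLi (1.05 equiv), Et2O, –78 °C; B(OiPr)3, –78 °C to rt; 1 M aq HCl
Reagents that add atoms: triisopropyl borate, CC(C)OB(OC(C)C)OC(C)C; water, O
Why: Selective mono bromine–lithium exchange of a symmetric 1,3-dibromoarene, borate trapping and acidic hydrolysis is the standard route to a 3-bromoarylboronic acid.

Step 4
Reactants: 5 2,5-bis(benzyloxy)-3-bromophenol; 9 [3-(benzyloxy)-5-bromophenyl]boronic acid (2 equiv)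
Product: 10 2,5-bis(benzyloxy)-1-[3-(benzyloxy)-5-bromophenoxy]-3-bromobenzene
Conditions: Cu(OAc)2 (2 equiv), pyridine, 4 Å molecular sieves, CH2Cl2, dry air, rt
Reagents that add atoms: none
Why: Chan–Lam oxidative O-arylation of a phenol with an unhindered arylboronic acid proceeds at room temperature, where both aryl bromides are inert to copper, so the diaryl ether should form with both cross-coupling handles intact.

Step 5
Reactants: 10 2,5-bis(benzyloxy)-1-[3-(benzyloxy)-5-bromophenoxy]-3-bromobenzene; 11 octa-1,7-diene
Product: 13 2,5-bis(benzyloxy)-1-(oct-7-en-1-yl)-3-[3-(benzyloxy)-5-(oct-7-en-1-yl)phenoxy]benzene, via B-(oct-7-enyl)-9-BBN 12 (not isolated)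
Conditions: 9-BBN (3 equiv), 11 (12 equiv), THF, 0 °C to rt, excess 11 removed in vacuo; then 10, Pd(OAc)2 (10 mol%), SPhos (20 mol%), 3 M aq K3PO4, THF, 65 °C
Reagents that add atoms: none
Why: Anti-Markovnikov mono-hydroboration of the diene used in excess, followed by a double B-alkyl Suzuki–Miyaura coupling, should install both oct-7-enyl arms at once; the bulky electron-rich phosphine supports oxidative addition at the bromide next to the benzyloxy group and fast reductive elimination over β-hydride elimination.

Step 6
Reactants: 13 2,5-bis(benzyloxy)-1-(oct-7-en-1-yl)-3-[3-(benzyloxy)-5-(oct-7-en-1-yl)phenoxy]benzene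
Product: 14 tri-O-benzyl 21-membered macrocyclic alkene (C7=C8 of the bridge; E/Z mixture)
Conditions: second-generation Grubbs catalyst RuCl2(=CHPh)(H2IMes)(PCy3) (2 × 5 mol%), 1,4-benzoquinone (20 mol%), CH2Cl2 (1 mM), 40 °C, argon sparge
Reagents that add atoms: none
Why: Ring-closing olefin metathesis: the ruthenium benzylidene exchanges with one terminal alkene of 13 to give a ruthenium alkylidene at C7 of that arm, which reacts with the terminal alkene of the other arm by [2+2] cycloaddition and cycloreversion through a ruthenacyclobutane, forming the C7=C8 double bond and releasing ethylene. The closest known reaction type is macrocyclic RCM of α,ω-dienes held together by a biaryl or diaryl ether unit, which is established for cyclophanes with long polymethylene bridges. The closure is a head-to-head macrocyclisation to an essentially strain-free 21-membered ring (14 bridge carbons, three atoms of each arene and the ether oxygen), helped by the bent diaryl ether with its two meta-disposed arms. No stereocentre is created, and the alkene geometry is irrelevant because step 7 saturates it. The step needs ring closure to win over acyclic diene metathesis oligomerisation, which 1 mM dilution and removal of ethylene should secure by funnelling oligomers back to the ring under thermodynamic control. It also needs suppression of ruthenium hydride alkene migration, which would give ring-contracted homologues and is countered by the 1,4-benzoquinone additive; the two equivalent monosubstituted termini are the only alkenes in 13, and the aryl benzyl ethers and the diaryl ether are inert to the catalyst.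

Step 7
Reactants: 14 tri-O-benzyl 21-membered macrocyclic alkene
Product: 15 target macrocycle (CNP0393720.0)
Conditions: H2 (1 atm), 10% Pd/C, EtOAc/MeOH, rt; filtration and concentration under argon
Reagents that add atoms: none
Why: Heterogeneous catalytic hydrogenation should saturate the disubstituted alkene and cleave all three aryl benzyl ethers by hydrogenolysis in one operation, while the diaryl ether and the arenes are untouched under these neutral conditions; the air-sensitive hydroquinone is handled under inert gas.

Compound list
1 | 2,6-dibromobenzene-1,4-diol (2,6-dibromohydroquinone) | Oc1cc(Br)c(O)c(Br)c1 | starting material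
2 | 2,5-bis(benzyloxy)-1,3-dibromobenzene | Brc1cc(OCc2ccccc2)cc(Br)c1OCc1ccccc1 | intermediate
3 | [2,5-bis(benzyloxy)-3-bromophenyl]lithium | [Li]c1cc(OCc2ccccc2)cc(Br)c1OCc1ccccc1 | intermediate
4 | dimethyl [2,5-bis(benzyloxy)-3-bromophenyl]boronate | COB(OC)c1cc(OCc2ccccc2)cc(Br)c1OCc1ccccc1 | intermediate
5 | 2,5-bis(benzyloxy)-3-bromophenol | Oc1cc(OCc2ccccc2)cc(Br)c1OCc1ccccc1 | intermediate
6 | 1-(benzyloxy)-3,5-dibromobenzene | Brc1cc(Br)cc(OCc2ccccc2)c1 | starting material
7 | [3-(benzyloxy)-5-bromophenyl]lithium | [Li]c1cc(Br)cc(OCc2ccccc2)c1 | intermediate
8 | diisopropyl [3-(benzyloxy)-5-bromophenyl]boronate | CC(C)OB(OC(C)C)c1cc(Br)cc(OCc2ccccc2)c1 | intermediate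
9 | [3-(benzyloxy)-5-bromophenyl]boronic acid | OB(O)c1cc(Br)cc(OCc2ccccc2)c1 | intermediate
10 | 2,5-bis(benzyloxy)-1-[3-(benzyloxy)-5-bromophenoxy]-3-bromobenzene | Brc1cc(OCc2ccccc2)cc(Oc2cc(OCc3ccccc3)cc(Br)c2OCc2ccccc2)c1 | intermediate
11 | octa-1,7-diene | C=CCCCCC=C | starting material
12 | 9-(oct-7-en-1-yl)-9-borabicyclo[3.3.1]nonane | C=CCCCCCCB1C2CCCC1CCC2 | intermediate
13 | 2,5-bis(benzyloxy)-1-(oct-7-en-1-yl)-3-[3-(benzyloxy)-5-(oct-7-en-1-yl)phenoxy]benzene | C=CCCCCCCc1cc(OCc2ccccc2)cc(Oc2cc(OCc3ccccc3)cc(CCCCCCC=C)c2OCc2ccccc2)c1 | intermediate
14 | tri-O-benzyl 21-membered macrocyclic alkene, C7=C8 in the bridge, E/Z mixture | C1=CCCCCCCc2cc(OCc3ccccc3)cc(c2)Oc2cc(OCc3ccccc3)cc(CCCCCC1)c2OCc2ccccc2 | intermediate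
15 | target macrocycle: diaryl ether cyclophane with a tetradecane-1,14-diyl bridge between C3 of the 2-aryloxyhydroquinone ring B and C5 of the 3-hydroxyphenoxy ring A | Oc1cc2cc(c1)Oc1cc(O)cc(c1O)CCCCCCCCCCCCCC2 | target

Total step count: 7. Longest linear sequence: 6 steps (steps 1, 2, 4, 5, 6, 7); step 3 is a one-step branch.

Steps most likely to fail

1. Step 6 (macrocyclic RCM). The risk is intermolecular metathesis to oligomers instead of ring closure, and double-bond migration before closure, which would contract the ring by one or more CH2 units. Fallback, from 13 back to 14 by reductive carbonyl coupling: Lemieux–Johnson cleavage of both terminal alkenes of 13 (K2OsO4·2H2O cat., NaIO4, 2,6-lutidine, dioxane/H2O, rt) should remove the two terminal CH2 groups as formaldehyde and give the bis(7-oxoheptyl) dialdehyde F1. Slow addition of F1 to low-valent titanium made from TiCl3 and Zn–Cu couple in refluxing DME (intramolecular McMurry coupling at high dilution) joins the two aldehyde carbons, again C7 and C8, and comes back to the route at 14.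

2. Step 4 (Chan–Lam etherification). The risk is slow O-arylation of the ortho-benzyloxy phenol, with protodeboronation and oxidative homocoupling of the boronic acid and oxidation of the electron-rich phenol taking over. Fallback, from 6 and 5 back to 10 by an Ullmann-type coupling with an aryl halide electrophile: the aryllithium 7, generated from 6 as in step 3, is quenched with I2 to give 1-(benzyloxy)-3-bromo-5-iodobenzene F2. Copper-catalysed coupling of F2 with phenol 5 (CuI, picolinic acid, K3PO4, DMSO, 70–80 °C) should take place at the iodide, the more reactive and unhindered halide, and comes back to the route at 10.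

3. Step 5 (double B-alkyl Suzuki–Miyaura coupling). The risk is incomplete coupling at the bromide flanked by the benzyloxy group, with protodebromination and β-hydride elimination of the alkylpalladium intermediate, and bis-hydroboration of the diene leading to cross-linking. Fallback, from 10 back to 13 with the polarity of the aryl carbons reversed: double bromine–lithium exchange of 10 (t-BuLi, 4.2 equiv, THF, –78 °C) should give the dilithio diaryl ether F3. Alkylation of F3 with commercial 8-bromooct-1-ene (DMPU, –78 °C to rt) comes back to the route at 13.

Further compounds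
F1 | step 6 | 7,7'-[bis(benzyloxy)phenylene / (benzyloxy)phenylene diaryl ether]diheptanal: 7-{2,5-bis(benzyloxy)-3-[3-(benzyloxy)-5-(7-oxoheptyl)phenoxy]phenyl}heptanal | O=CCCCCCCc1cc(OCc2ccccc2)cc(Oc2cc(OCc3ccccc3)cc(CCCCCCC=O)c2OCc2ccccc2)c1
F2 | step 4 | 1-(benzyloxy)-3-bromo-5-iodobenzene | Brc1cc(I)cc(OCc2ccccc2)c1
F3 | step 5 | dilithio diaryl ether: {2,5-bis(benzyloxy)-3-[3-(benzyloxy)-5-lithiophenoxy]phenyl}lithium | [Li]c1cc(OCc2ccccc2)cc(Oc2cc(OCc3ccccc3)cc([Li])c2OCc2ccccc2)c1
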